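**Conventions.** Briarane numbering is used: C1 is the quaternary ring-fusion carbon bearing the C15 methyl; C2–C9 are the other carbons of the ten-membered ring B (C2 next to C1); C10 is the ring-fusion CH; C11–C14 complete ring A; C16 is the exocyclic CH2 on C5; C17(C18)/C19 are CH(CH3)/C=O of lactone ring C; C20 is the methyl on C11. On ring A, β is the face of the C15 methyl. Target = (1S,2S,3Z,6S,7R,8R,9S,10S,11S,12R,17R). L1 = N-[2-(4-isopropyl-4,5-dihydrooxazol-2-yl)-6-methylphenyl]methanesulfonamide; L2 = 3,6-di-tert-butyl-1,8-bis(4-isopropyl-4,5-dihydrooxazol-2-yl)-9H-carbazole.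

**Assumption.** In the catalyst- or ligand-controlled steps (2, 13, 19, 28) the antipode of the chiral controller that gives the stated configuration is used; the one written in steps 2 and 28 is nominal.

## Retrosynthetic overview

1. Ring B is closed last by ring-closing metathesis across C3=C4 of a C2-vinyl/C5-vinyl precursor that already carries rings A and C.
2. Ring C and the C6–Cl/C7–O pair come from the new step: a chromium-catalysed asymmetric γ-chloroallylation of a C7 aldehyde with a 2-vinyl-3-chloroallyl bromide (C6–C7 bond); the new C7 hydroxyl then lactonises onto a C19 Weinreb amide.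
3. C8 (tertiary OH) and C17 are set earlier on a temporary butenolide whose ring oxygen sits on C9 (epoxidation anti to ring A, reductive opening, Fráter–Seebach methylation); it is then opened to the Weinreb amide and O9 is acetylated.
4. That butenolide comes from a ring A C9 aldehyde and a (Z)-β-iodoenoate (Nozaki–Hiyama–Kishi coupling/lactonisation); C2 comes from an asymmetric vinylation of a C2 aldehyde.
5. Ring A is made first by a catalytic asymmetric Diels–Alder reaction (C1, C10) and diene cis-dihydroxylation (C11, C12). Ring order: A, temporary butenolide, C, B.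

## Route

Step 1
Reactants: 1 pent-1-en-3-one
Product: 2 (Z)-triisopropyl(penta-1,3-dien-3-yloxy)silane
Conditions: iPr3SiOTf, Et3N, CH2Cl2, 0 °C → rt
Reagents that add atoms: triisopropylsilyl triflate (CC(C)[Si](C(C)C)(C(C)C)OS(=O)(=O)C(F)(F)F)
Why: Soft enolisation/O-silylation of the enone gives the 2-silyloxydiene as the Z enol ether (methyl anti to the vinyl group), the geometry that allows a reactive s-cis diene.

Step 2
Reactants: 2 (Z)-triisopropyl(penta-1,3-dien-3-yloxy)silane; 3 ethyl (E)-3-methyl-4-oxobut-2-enoate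
Product: 4 ethyl (1S,2S,6S)-6-formyl-2,6-dimethyl-3-(triisopropylsilyloxy)cyclohex-3-ene-1-carboxylate (C15 methyl β; CHO α; C9 ester β; C20 methyl α)
Conditions: (R)-B-(o-tolyl)oxazaborolidine of α,α-diphenylprolinol·HNTf2 (20 mol %), CH2Cl2, −78 → −40 °C
Reagents that add atoms: none
Why: Catalytic enantioselective Diels–Alder reaction: the cationic oxazaborolidine binds the formyl group, so the methyl-bearing nucleophilic diene terminus bonds to the carbon β to CHO (silyloxy para to the quaternary carbon), the E dienophile fixes CHO trans to CO2Et (C15 methyl cis to C9), and the catalyst shields one enal face to set C1 and C10 absolutely; the C11 configuration from the endo-CHO transition state is erased in step 6.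

Step 3
Reactants: 4 ethyl (1S,2S,6S)-6-formyl-2,6-dimethyl-3-(triisopropylsilyloxy)cyclohex-3-ene-1-carboxylate
Product: 5 ethyl 6-(hydroxymethyl)-2,6-dimethyl-3-(triisopropylsilyloxy)cyclohex-3-ene-1-carboxylate (configuration as 4)
Conditions: NaBH4, EtOH, −20 °C; AcOH quench
Reagents that add atoms: none
Why: Chemoselective borohydride reduction of the aldehyde in the presence of the ester and the silyl enol ether; no stereocentre is touched.

Step 4
Reactants: 5 ethyl 6-(hydroxymethyl)-2,6-dimethyl-3-(triisopropylsilyloxy)cyclohex-3-ene-1-carboxylate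
Product: 6 ethyl 6-[(tert-butyldimethylsilyloxy)methyl]-2,6-dimethyl-3-(triisopropylsilyloxy)cyclohex-3-ene-1-carboxylate
Conditions: t-BuMe2SiCl, imidazole, DMF, 0 °C → rt
Reagents that add atoms: tert-butyldimethylsilyl chloride (CC(C)(C)[Si](C)(C)Cl)
Why: Standard silylation protects the C2 primary alcohol through the enolate, palladium and osmium steps and prevents lactonisation onto the C9 ester.

Step 5
Reactants: 6 ethyl 6-[(tert-butyldimethylsilyloxy)methyl]-2,6-dimethyl-3-(triisopropylsilyloxy)cyclohex-3-ene-1-carboxylate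
Product: 7 ethyl 6-[(tert-butyldimethylsilyloxy)methyl]-2,6-dimethyl-3-oxocyclohex-4-ene-1-carboxylate (C12 ketone; C13=C14)
Conditions: Pd(OAc)2 (10 mol %), O2 (1 atm), DMSO, 60 °C
Reagents that add atoms: none
Why: Saegusa–Ito oxidation: the palladium enolate formed from the regiodefined enol ether can undergo β-hydride elimination only toward C14, which places the C13=C14 double bond where the target has it.

Step 6
Reactants: 7 ethyl 6-[(tert-butyldimethylsilyloxy)methyl]-2,6-dimethyl-3-oxocyclohex-4-ene-1-carboxylate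
Product: 9 ethyl 6-[(tert-butyldimethylsilyloxy)methyl]-2,6-dimethyl-3-(trifluoromethylsulfonyloxy)cyclohexa-2,4-diene-1-carboxylate, via potassium dienolate 8 (not isolated)
Conditions: KN(SiMe3)2, THF, −78 °C; then PhNTf2, −78 → 0 °C
Reagents that add atoms: N-phenylbis(trifluoromethanesulfonimide) (O=S(=O)(N(c1ccccc1)S(=O)(=O)C(F)(F)F)C(F)(F)F)
Why: Kinetic deprotonation at the only α′ position of the enone (C11; C1 is quaternary) and O-triflation of the dienolate give the cross-conjugated dienyl triflate and planarise C11.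

Step 7
Reactants: 9 ethyl 6-[(tert-butyldimethylsilyloxy)methyl]-2,6-dimethyl-3-(trifluoromethylsulfonyloxy)cyclohexa-2,4-diene-1-carboxylate
Product: 10 ethyl 6-[(tert-butyldimethylsilyloxy)methyl]-2,6-dimethylcyclohexa-2,4-diene-1-carboxylate
Conditions: Pd(OAc)2 (5 mol %), PPh3 (10 mol %), HCO2H, n-Bu3N, DMF, 60 °C
Reagents that add atoms: none
Why: Palladium-catalysed formate reduction of an enol triflate (oxidative addition to zerovalent palladium, formate exchange with loss of CO2, reductive elimination of C–H) gives the 1,3-diene without touching ester or silyl ether.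

Step 8
Reactants: 10 ethyl 6-[(tert-butyldimethylsilyloxy)methyl]-2,6-dimethylcyclohexa-2,4-diene-1-carboxylate
Product: 11 ethyl 6-[(tert-butyldimethylsilyloxy)methyl]-2,3-dihydroxy-2,6-dimethylcyclohex-4-ene-1-carboxylate (11α-OH; 12α-OH; C20 methyl β; C15 methyl β; C9 ester β)
Conditions: OsO4 (2 mol %), N-methylmorpholine N-oxide, acetone/H2O, 0 °C → rt
Reagents that add atoms: N-methylmorpholine N-oxide (C[N+]1([O-])CCOCC1); water (O)
Why: Upjohn dihydroxylation: OsO4 adds syn to the more electron-rich trisubstituted C11=C12 bond (C13=C14 is shielded by the quaternary C1) from the α face, anti to the adjacent C10 ester and the pseudo-axial C15 methyl, which sets C11 and C12 together as the cis-diol.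

Step 9
Reactants: 11 ethyl 6-[(tert-butyldimethylsilyloxy)methyl]-2,3-dihydroxy-2,6-dimethylcyclohex-4-ene-1-carboxylate
Product: 12 acetonide ester (C11/C12 O-isopropylidene derivative of 11)
Conditions: 2,2-dimethoxypropane, PPTS (cat.), CH2Cl2, rt
Reagents that add atoms: 2,2-dimethoxypropane (COC(C)(C)OC)
Why: Acid-catalysed transketalisation protects the cis-diol against the hydride, base and oxidation steps that follow.

Step 10
Reactants: 12 acetonide ester
Product: 13 ring A aldehyde (acetonide; C2H2OTBS; C9 = CHO on the β face of C10)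
Conditions: iBu2AlH (1.1 equiv), CH2Cl2, −78 °C; aq. KNaC4H4O6
Reagents that add atoms: none
Why: Low-temperature iBu2AlH reduction stops at the aluminium hemiacetal of the hindered ester, which gives the aldehyde on work-up; the non-basic conditions keep C10 intact.

Step 11
Reactants: 14 tert-butyl(diphenyl)(prop-2-yn-1-yloxy)silane
Product: 16 methyl 4-(tert-butyldiphenylsilyloxy)but-2-ynoate, via lithium acetylide 15 (not isolated)
Conditions: n-BuLi, THF, −78 °C; then ClCO2Me, −78 → 0 °C
Reagents that add atoms: methyl chloroformate (COC(=O)Cl)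
Why: Deprotonation of the terminal alkyne and C-acylation of the acetylide with the chloroformate.

Step 12
Reactants: 16 methyl 4-(tert-butyldiphenylsilyloxy)but-2-ynoate
Product: 17 methyl (Z)-4-(tert-butyldiphenylsilyloxy)-3-iodobut-2-enoate
Conditions: NaI, AcOH, 70 °C
Reagents that add atoms: sodium iodide ([Na+].[I-])
Why: Conjugate hydroiodination of the ynoate is an anti addition that places iodine cis to the ester (Z β-iodoenoate).

Step 13
Reactants: 13 ring A aldehyde; 17 methyl (Z)-4-(tert-butyldiphenylsilyloxy)-3-iodobut-2-enoate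
Product: 19 (9S)-butenolide with ring oxygen on C9 (C8=C17; C8 bears CH2OSiPh2t-Bu; C9 bears ring A), via hydroxy enoate 18 (not isolated)
Conditions: CrCl2 (4 equiv), the appropriate enantiomer of L1 (4.4 equiv), Et3N, NiCl2 (2 mol %), THF, rt; aq. NH4Cl
Reagents that add atoms: none
Why: Nozaki–Hiyama–Kishi alkenylation of the aldehyde with retention of olefin geometry, in which the chiral sulfonamide–chromium complex controls the new C9 carbinol (9S); the cis ester then lactonises to the butenolide.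

Step 14
Reactants: 19 (9S)-butenolide
Product: 20 (8S,9S,17S)-8,17-epoxy lactone (epoxide oxygen trans to ring A on the lactone)
Conditions: t-BuOOH, n-BuLi, THF, −78 → −20 °C
Reagents that add atoms: tert-butyl hydroperoxide (CC(C)(C)OO)
Why: Weitz–Scheffer nucleophilic epoxidation: the peroxide anion adds to C8 anti to the bulky ring A substituent on the adjacent γ-carbon C9, which fixes the C8–O bond with the target configuration.

Step 15
Reactants: 20 (8S,9S,17S)-8,17-epoxy lactone
Product: 21 (8S,9S)-β-hydroxy lactone (8-OH trans to ring A; C17H2)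
Conditions: SmI2 (2.5 equiv), Me2NCH2CH2OH, HMPA, THF, −40 °C
Reagents that add atoms: none
Why: Samarium diiodide reduction of an α,β-epoxy lactone cleaves the Cα–O bond and leaves the C8 carbinol untouched.

Step 16
Reactants: 21 (8S,9S)-β-hydroxy lactone
Product: 23 (8S,9S,17R)-α-methyl-β-hydroxy lactone (C18 methyl trans to 8-OH), via dilithium alkoxide enolate 22 (not isolated)
Conditions: LiN(iPr)2 (2.5 equiv), THF, −78 → −40 °C; then MeI, DMPU, −78 → −30 °C
Reagents that add atoms: iodomethane (CI)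
Why: Fráter–Seebach alkylation: the chelated alkoxide–enolate dianion is methylated anti to the C8 oxygen, which gives the 17R configuration of the target.

Step 17
Reactants: 23 (8S,9S,17R)-α-methyl-β-hydroxy lactone
Product: 24 C2 primary alcohol (TBS removed; TBDPS, acetonide and lactone kept)
Conditions: HF·pyridine, pyridine, THF, 0 °C
Reagents that add atoms: none
Why: Buffered fluoride cleaves the primary TBS ether much faster than the TBDPS ether and leaves acetonide and lactone intact.

Step 18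
Reactants: 24 C2 primary alcohol
Product: 25 C2 aldehyde
Conditions: Dess–Martin periodinane, NaHCO3, CH2Cl2, rt
Reagents that add atoms: none
Why: Dess–Martin oxidation of the neopentyl primary alcohol to a non-enolisable aldehyde; the tertiary C8 alcohol is inert.

Step 19
Reactants: 25 C2 aldehyde
Product: 26 (2S)-allylic alcohol (C2 vinyl carbinol)
Conditions: CH2=CHI, CrCl2 (4 equiv), the appropriate enantiomer of L1 (4.4 equiv), Et3N, NiCl2 (2 mol %), THF, rt
Reagents that add atoms: vinyl iodide (C=CI)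
Why: Asymmetric Nozaki–Hiyama–Kishi vinylation, chemoselective for the aldehyde over the lactone, in which the chiral sulfonamide–chromium complex delivers the 2S carbinol next to the quaternary C1.

Step 20
Reactants: 26 (2S)-allylic alcohol
Product: 27 tetraol lactone (free OH at C2, C8, C11, C12)
Conditions: AcOH/H2O (4:1), 45 °C
Reagents that add atoms: none
Why: Mild acid hydrolysis of the acetonide frees the C11/C12 diol while the TBDPS ether, lactone and allylic alcohol survive.

Step 21
Reactants: 27 tetraol lactone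
Product: 28 (2S,8S,9S,17R)-Weinreb amide pentaol (C19 = C(O)N(OMe)Me; free OH at C2, C8, C9, C11, C12)
Conditions: AlMe3, MeNH(OMe)·HCl, CH2Cl2, 0 °C → rt
Reagents that add atoms: N,O-dimethylhydroxylamine hydrochloride (CNOC.Cl)
Why: Weinreb aminolysis with the aluminium amide opens the lactone, freeing 9-OH for acetylation and leaving C19 as an acyl donor that can later lactonise only onto O7.

Step 22
Reactants: 28 (2S,8S,9S,17R)-Weinreb amide pentaol
Product: 29 triacetate (2-OAc; 9-OAc; 12-OAc; 8-OH and 11-OH free; C7H2OSiPh2t-Bu)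
Conditions: Ac2O, pyridine, DMAP (cat.), CH2Cl2, 0 °C → rt (crude 28 used at once)
Reagents that add atoms: acetic anhydride (CC(=O)OC(C)=O)
Why: DMAP-catalysed acetylation esterifies the three secondary alcohols and leaves the hindered tertiary alcohols free, which installs all three acetates of the target at once and blocks relactonisation onto O9.

Step 23
Reactants: 29 triacetate
Product: 30 C7 primary alcohol triacetate
Conditions: HF·pyridine, pyridine, THF, rt
Reagents that add atoms: none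
Why: Fluoride desilylation of the TBDPS ether under weakly acidic buffering that avoids acetate migration.

Step 24
Reactants: 30 C7 primary alcohol triacetate
Product: 31 tris(triethylsilyl) ether (O7, O8, O11)
Conditions: Et3SiOTf (3.5 equiv), 2,6-lutidine, CH2Cl2, −78 → 0 °C
Reagents that add atoms: triethylsilyl triflate (CC[Si](CC)(CC)OS(=O)(=O)C(F)(F)F)
Why: Silylation with the triflate covers the primary and both tertiary alcohols, so that O8 becomes a non-chelating group for the Felkin–Anh-controlled addition in step 28.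

Step 25
Reactants: 31 tris(triethylsilyl) ether
Product: 32 (8R)-C7 aldehyde bis(triethylsilyl) ether
Conditions: (COCl)2, DMSO, CH2Cl2, −78 → −40 °C; then Et3N, → −10 °C
Reagents that add atoms: none
Why: Under Swern conditions a primary triethylsilyl ether is converted directly into the aldehyde while tertiary silyl ethers are untouched, which avoids a free α-hydroxy aldehyde.

Step 26
Reactants: 33 prop-2-yn-1-ol
Product: 35 (Z)-2-(chloromethylidene)but-3-en-1-ol, via alkenylmagnesium alkoxide 34 (not isolated)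
Conditions: CH2=CHMgCl (3 equiv), CuI (10 mol %), THF, 0 °C → reflux; then N-chlorosuccinimide, −40 °C → rt
Reagents that add atoms: vinylmagnesium chloride (C=C[Mg]Cl); N-chlorosuccinimide (O=C1CCC(=O)N1Cl)
Why: Hydroxyl-directed copper-catalysed anti carbomagnesiation of propargyl alcohol gives the chelated alkenylmagnesium, whose C–Mg bond is chlorinated with retention, fixing Cl cis to the CH2O group.

Step 27
Reactants: 35 (Z)-2-(chloromethylidene)but-3-en-1-ol
Product: 36 (Z)-2-(bromomethyl)-1-chlorobuta-1,3-diene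
Conditions: CBr4, PPh3, CH2Cl2, 0 °C
Reagents that add atoms: carbon tetrabromide (BrC(Br)(Br)Br)
Why: Appel bromination of the primary allylic alcohol by SN2 displacement at CH2.

Step 28
Reactants: 32 (8R)-C7 aldehyde bis(triethylsilyl) ether; 36 (Z)-2-(bromomethyl)-1-chlorobuta-1,3-diene
Product: 40 seco-triene lactone (2S,6S,7R,8R,9S,17R; rings A and C complete; C2 vinyl and C5 vinyl groups; free 8-OH and 11-OH), via allylchromium dichloride 37 (not isolated), via trimethylsilyl ether 38 (not isolated), via triol amide 39 (not isolated)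
Conditions: CrCl2 (15 mol %), (S,S)-L2 (17 mol %), Mn (3 equiv), Me3SiCl (2 equiv), iPr2NEt (30 mol %), THF, 0 °C; then 1 M aq. HCl, THF, rt
Reagents that add atoms: none
Why: Proposed new method: divalent chromium (regenerated by Mn) inserts into the allylic C–Br bond, and the 2-vinyl-γ-chloroallylchromium equilibrates by 1,3-metallotropic shift to the isomer with Cl trans to the CH2–Cr carbon. It adds through its Cl-bearing γ-carbon in a closed chair transition state (Cl and the aldehyde substituent equatorial) to give the anti chlorohydrin (6S,7R), with the aldehyde face fixed by polar Felkin–Anh control from the α-OSiEt3 group reinforced by the chiral ligand; Me3SiCl turns the catalyst over, and the acid work-up removes the silyl groups and closes the γ-lactone onto the Weinreb amide. The closest known reaction type is the Nozaki–Hiyama allylation of aldehydes with the γ-chloroallylchromium made from 1,3-dichloropropene, here extended to a 2-vinyl reagent, a fully substituted chiral α-silyloxy aldehyde and ligand-controlled anti selectivity.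

Step 29
Reactants: 40 seco-triene lactone
Product: 41 target CNP0285654.2
Conditions: second-generation Hoveyda–Grubbs catalyst RuCl2(=CH-C6H4-2-OiPr)(H2IMes) (10 mol %), toluene (1 mM), 80 °C
Reagents that add atoms: none
Why: Ring-closing metathesis between the C2 vinyl group and the terminal alkene of the diene (the 1,1-disubstituted C5=C16 and ring A olefins are unreactive) closes ring B with loss of ethylene; the Z C3=C4 olefin is expected because the E isomer of this trans-fused cyclodecadiene is much more strained.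

## Compound list

1 | pent-1-en-3-one | CCC(=O)C=C | starting material
2 | (Z)-triisopropyl(penta-1,3-dien-3-yloxy)silane | C/C=C(/C=C)O[Si](C(C)C)(C(C)C)C(C)C | intermediate
3 | ethyl (E)-3-methyl-4-oxobut-2-enoate | CCOC(=O)/C=C(\C)C=O | starting material
4 | ethyl (1S,2S,6S)-6-formyl-2,6-dimethyl-3-(triisopropylsilyloxy)cyclohex-3-ene-1-carboxylate | O=C[C@@]1(C)CC=C(O[Si](C(C)C)(C(C)C)C(C)C)[C@@H](C)[C@@H]1C(=O)OCC | intermediate
5 | ethyl 6-(hydroxymethyl)-2,6-dimethyl-3-(triisopropylsilyloxy)cyclohex-3-ene-1-carboxylate | OC[C@@]1(C)CC=C(O[Si](C(C)C)(C(C)C)C(C)C)[C@@H](C)[C@@H]1C(=O)OCC | intermediate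
6 | TBS ether of 5 | CC(C)(C)[Si](C)(C)OC[C@@]1(C)CC=C(O[Si](C(C)C)(C(C)C)C(C)C)[C@@H](C)[C@@H]1C(=O)OCC | intermediate
7 | enone (C12 ketone, C13=C14) | CC(C)(C)[Si](C)(C)OC[C@@]1(C)C=CC(=O)[C@@H](C)[C@@H]1C(=O)OCC | intermediate
8 | potassium dienolate of 7 (not isolated) | CC(C)(C)[Si](C)(C)OC[C@@]1(C)C=CC(O[K])=C(C)[C@@H]1C(=O)OCC | intermediate
9 | dienyl triflate | CC(C)(C)[Si](C)(C)OC[C@@]1(C)C=CC(OS(=O)(=O)C(F)(F)F)=C(C)[C@@H]1C(=O)OCC | intermediate
10 | cyclohexa-2,4-diene ester | CC(C)(C)[Si](C)(C)OC[C@@]1(C)C=CC=C(C)[C@@H]1C(=O)OCC | intermediate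
11 | cis-diol ester (11α-OH, 12α-OH) | CC(C)(C)[Si](C)(C)OC[C@@]1(C)C=C[C@@H](O)[C@@](C)(O)[C@@H]1C(=O)OCC | intermediate
12 | acetonide ester | CC(C)(C)[Si](C)(C)OC[C@@]1(C)C=C[C@H]2OC(C)(C)O[C@@]2(C)[C@@H]1C(=O)OCC | intermediate
13 | ring A aldehyde (C9 = CHO) | CC(C)(C)[Si](C)(C)OC[C@@]1(C)C=C[C@H]2OC(C)(C)O[C@@]2(C)[C@@H]1C=O | intermediate
14 | tert-butyl(diphenyl)(prop-2-yn-1-yloxy)silane | C#CCO[Si](c1ccccc1)(c1ccccc1)C(C)(C)C | starting material
15 | lithium acetylide of 14 (not isolated) | [Li]C#CCO[Si](c1ccccc1)(c1ccccc1)C(C)(C)C | intermediate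
16 | methyl 4-(tert-butyldiphenylsilyloxy)but-2-ynoate | COC(=O)C#CCO[Si](c1ccccc1)(c1ccccc1)C(C)(C)C | intermediate
17 | methyl (Z)-4-(tert-butyldiphenylsilyloxy)-3-iodobut-2-enoate | COC(=O)/C=C(\I)CO[Si](c1ccccc1)(c1ccccc1)C(C)(C)C | intermediate
18 | (9S,Z)-hydroxy enoate (not isolated) | CC(C)(C)[Si](C)(C)OC[C@@]1(C)C=C[C@H]2OC(C)(C)O[C@@]2(C)[C@@H]1[C@H](O)/C(CO[Si](c3ccccc3)(c4ccccc4)C(C)(C)C)=C\C(=O)OC | intermediate
19 | (9S)-butenolide with ring oxygen on C9 | CC(C)(C)[Si](C)(C)OC[C@@]1(C)C=C[C@H]2OC(C)(C)O[C@@]2(C)[C@@H]1[C@@H]3OC(=O)C=C3CO[Si](c4ccccc4)(c5ccccc5)C(C)(C)C | intermediate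
20 | (8S,9S,17S)-8,17-epoxy lactone | CC(C)(C)[Si](C)(C)OC[C@@]1(C)C=C[C@H]2OC(C)(C)O[C@@]2(C)[C@@H]1[C@@H]3OC(=O)[C@H]4O[C@]43CO[Si](c5ccccc5)(c6ccccc6)C(C)(C)C | intermediate
21 | (8S,9S)-β-hydroxy lactone | CC(C)(C)[Si](C)(C)OC[C@@]1(C)C=C[C@H]2OC(C)(C)O[C@@]2(C)[C@@H]1[C@@H]3OC(=O)C[C@]3(O)CO[Si](c4ccccc4)(c5ccccc5)C(C)(C)C | intermediate
22 | dilithium alkoxide enolate of 21 (not isolated) | CC(C)(C)[Si](C)(C)OC[C@@]1(C)C=C[C@H]2OC(C)(C)O[C@@]2(C)[C@@H]1[C@@H]3OC(O[Li])=C[C@]3(O[Li])CO[Si](c4ccccc4)(c5ccccc5)C(C)(C)C | intermediate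
23 | (8S,9S,17R)-α-methyl-β-hydroxy lactone | CC(C)(C)[Si](C)(C)OC[C@@]1(C)C=C[C@H]2OC(C)(C)O[C@@]2(C)[C@@H]1[C@@H]3OC(=O)[C@H](C)[C@]3(O)CO[Si](c4ccccc4)(c5ccccc5)C(C)(C)C | intermediate
24 | C2 primary alcohol | OC[C@@]1(C)C=C[C@H]2OC(C)(C)O[C@@]2(C)[C@@H]1[C@@H]3OC(=O)[C@H](C)[C@]3(O)CO[Si](c4ccccc4)(c5ccccc5)C(C)(C)C | intermediate
25 | C2 aldehyde | O=C[C@@]1(C)C=C[C@H]2OC(C)(C)O[C@@]2(C)[C@@H]1[C@@H]3OC(=O)[C@H](C)[C@]3(O)CO[Si](c4ccccc4)(c5ccccc5)C(C)(C)C | intermediate
26 | (2S)-allylic alcohol | C=C[C@H](O)[C@@]1(C)C=C[C@H]2OC(C)(C)O[C@@]2(C)[C@@H]1[C@@H]3OC(=O)[C@H](C)[C@]3(O)CO[Si](c4ccccc4)(c5ccccc5)C(C)(C)C | intermediate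
27 | tetraol lactone | C=C[C@H](O)[C@@]1(C)C=C[C@@H](O)[C@@](C)(O)[C@@H]1[C@@H]2OC(=O)[C@H](C)[C@]2(O)CO[Si](c3ccccc3)(c4ccccc4)C(C)(C)C | intermediate
28 | (2S,8S,9S,17R)-Weinreb amide pentaol | C=C[C@H](O)[C@@]1(C)C=C[C@@H](O)[C@@](C)(O)[C@@H]1[C@H](O)[C@@](O)(CO[Si](c2ccccc2)(c3ccccc3)C(C)(C)C)[C@@H](C)C(=O)N(C)OC | intermediate
29 | triacetate (2-OAc, 9-OAc, 12-OAc) | C=C[C@H](OC(C)=O)[C@@]1(C)C=C[C@@H](OC(C)=O)[C@@](C)(O)[C@@H]1[C@H](OC(C)=O)[C@@](O)(CO[Si](c2ccccc2)(c3ccccc3)C(C)(C)C)[C@@H](C)C(=O)N(C)OC | intermediate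
30 | C7 primary alcohol triacetate | C=C[C@H](OC(C)=O)[C@@]1(C)C=C[C@@H](OC(C)=O)[C@@](C)(O)[C@@H]1[C@H](OC(C)=O)[C@@](O)(CO)[C@@H](C)C(=O)N(C)OC | intermediate
31 | tris(triethylsilyl) ether (O7, O8, O11) | C=C[C@H](OC(C)=O)[C@@]1(C)C=C[C@@H](OC(C)=O)[C@@](C)(O[Si](CC)(CC)CC)[C@@H]1[C@H](OC(C)=O)[C@@](O[Si](CC)(CC)CC)(CO[Si](CC)(CC)CC)[C@@H](C)C(=O)N(C)OC | intermediate
32 | (8R)-C7 aldehyde bis(triethylsilyl) ether | C=C[C@H](OC(C)=O)[C@@]1(C)C=C[C@@H](OC(C)=O)[C@@](C)(O[Si](CC)(CC)CC)[C@@H]1[C@H](OC(C)=O)[C@@](O[Si](CC)(CC)CC)(C=O)[C@@H](C)C(=O)N(C)OC | intermediate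
33 | prop-2-yn-1-ol | C#CCO | starting material
34 | (Z)-alkenylmagnesium alkoxide (not isolated) | Cl[Mg]OC/C(C=C)=C\[Mg]Cl | intermediate
35 | (Z)-2-(chloromethylidene)but-3-en-1-ol | OC/C(C=C)=C\Cl | intermediate
36 | (Z)-2-(bromomethyl)-1-chlorobuta-1,3-diene | BrC/C(C=C)=C\Cl | intermediate
37 | 2-vinyl-γ-chloroallylchromium dichloride, ligand omitted (not isolated) | Cl[Cr](Cl)C/C(C=C)=C/Cl | intermediate
38 | (6S,7R)-chlorohydrin O7-trimethylsilyl ether (not isolated) | C=C[C@H](OC(C)=O)[C@@]1(C)C=C[C@@H](OC(C)=O)[C@@](C)(O[Si](CC)(CC)CC)[C@@H]1[C@H](OC(C)=O)[C@@](O[Si](CC)(CC)CC)([C@@H](O[Si](C)(C)C)[C@@H](Cl)C(=C)C=C)[C@@H](C)C(=O)N(C)OC | intermediate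
39 | (6S,7R,8S)-triol Weinreb amide (not isolated) | C=C[C@H](OC(C)=O)[C@@]1(C)C=C[C@@H](OC(C)=O)[C@@](C)(O)[C@@H]1[C@H](OC(C)=O)[C@@](O)([C@@H](O)[C@@H](Cl)C(=C)C=C)[C@@H](C)C(=O)N(C)OC | intermediate
40 | seco-triene lactone (2S,6S,7R,8R,9S,17R) | C=C[C@H](OC(C)=O)[C@@]1(C)C=C[C@@H](OC(C)=O)[C@@](C)(O)[C@@H]1[C@H](OC(C)=O)[C@]2(O)[C@@H](C)C(=O)O[C@H]2[C@@H](Cl)C(=C)C=C | intermediate
41 | CNP0285654.2, (1S,2S,3Z,6S,7R,8R,9S,10S,11S,12R,17R)-2,9,12-triacetoxy-6-chloro-8,11-dihydroxybriara-3,5(16),13-trien-19,7-olide | C=C1/C=C\[C@H](OC(C)=O)[C@@]2(C)C=C[C@@H](OC(C)=O)[C@@](C)(O)[C@@H]2[C@H](OC(C)=O)[C@]2(O)[C@@H](C)C(=O)O[C@H]2[C@H]1Cl | target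

## Step count and risks

Total step count: 29. Longest linear sequence: 25 steps (steps 1–10, 13–25, 28, 29).

**Step 16 (Fráter–Seebach methylation).** The directing alkoxide is tertiary and the methyl must enter on the face that carries the CH2OSiPh2t-Bu group, so selectivity or conversion may be poor. The fallback sets out from 21 and comes back at 23. The dianion of 21 (LiN(iPr)2, THF, −78 °C) is aminomethylated with N,N-dimethylmethyleneiminium iodide to give the Mannich base F1. Quaternisation with MeI and elimination (NaHCO3, MeOH) give the α-methylene-β-hydroxy lactone F2. Hydroxyl-directed hydrogenation (H2, [Rh(nbd)(dppb)]BF4, CH2Cl2) then adds hydrogen to C17 on the face of the coordinating C8–OH and gives 23.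

**Step 28 (proposed new γ-chloroallylation).** The reagent class, the hindered aldehyde and the required anti/Felkin selectivity are all untested. The fallback uses known chemistry, sets out from 32 and comes back at 39 and so at 40. Commercial 2-(bromomethyl)buta-1,3-diene is alkylated onto tetrahydrothiophene to give the sulfonium bromide F3. Its ylide (KN(SiMe3)2, THF, −78 °C) adds to 32 in a Corey–Chaykovsky-type epoxidation to give the trans dienyl epoxide F4, with the Felkin–Anh face of the α-silyloxy aldehyde. Chloride (TiCl4, CH2Cl2, −78 °C) opens the vinyl epoxide at the allylic carbon C6 with inversion to give the anti chlorohydrin F5. The acid work-up of step 28 (1 M aq. HCl, THF) then removes the silyl groups to give 39, which lactonises to 40.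

**Step 29 (ring-closing metathesis).** A ten-membered ring, a hindered C2 vinyl group and a diene partner make oligomerisation or a stalled vinylcarbene likely. The fallback closes ring B at C6–C7 instead; it sets out from 31 and 36 and comes back at 41. Z-selective cross-metathesis with a cyclometalated ruthenium nitrato alkylidene, Ru(NO3)(=CH-C6H4-2-OiPr)(C,C-chelating N-adamantyl-N′-mesitylimidazolin-2-ylidene), joins C3 and C4 first and gives the acyclic (3Z)-diene allylic bromide F6. Swern oxidation as in step 25 gives the aldehyde F7. The conditions of step 28, run at high dilution (1 mM), then close the ring by intramolecular chromium-mediated allylation, an established way to form cyclodecadienes, and give the macrocyclic trimethylsilyl ether F8. The same acid work-up gives the macrocyclic triol amide F9, which lactonises to 41.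

## Further compounds

F1 | step 16 | Mannich base (17-CH2NMe2 lactone) | CC(C)(C)[Si](C)(C)OC[C@@]1(C)C=C[C@H]2OC(C)(C)O[C@@]2(C)[C@@H]1[C@@H]3OC(=O)[C@H](CN(C)C)[C@]3(O)CO[Si](c4ccccc4)(c5ccccc5)C(C)(C)C
F2 | step 16 | α-methylene-β-hydroxy lactone | CC(C)(C)[Si](C)(C)OC[C@@]1(C)C=C[C@H]2OC(C)(C)O[C@@]2(C)[C@@H]1[C@@H]3OC(=O)C(=C)[C@]3(O)CO[Si](c4ccccc4)(c5ccccc5)C(C)(C)C
F3 | step 28 | 1-(2-methylidenebut-3-en-1-yl)tetrahydrothiophenium bromide | C=CC(=C)C[S+]1CCCC1.[Br-]
F4 | step 28 | trans C6–C7 dienyl epoxide | C=C[C@H](OC(C)=O)[C@@]1(C)C=C[C@@H](OC(C)=O)[C@@](C)(O[Si](CC)(CC)CC)[C@@H]1[C@H](OC(C)=O)[C@@](O[Si](CC)(CC)CC)([C@H]2O[C@@H]2C(=C)C=C)[C@@H](C)C(=O)N(C)OC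
F5 | step 28 | anti chlorohydrin bis(triethylsilyl) ether | C=C[C@H](OC(C)=O)[C@@]1(C)C=C[C@@H](OC(C)=O)[C@@](C)(O[Si](CC)(CC)CC)[C@@H]1[C@H](OC(C)=O)[C@@](O[Si](CC)(CC)CC)([C@@H](O)[C@@H](Cl)C(=C)C=C)[C@@H](C)C(=O)N(C)OC
F6 | step 29 | acyclic (3Z)-diene allylic bromide tris(triethylsilyl) ether | Cl/C=C(\CBr)/C=C\[C@H](OC(C)=O)[C@@]1(C)C=C[C@@H](OC(C)=O)[C@@](C)(O[Si](CC)(CC)CC)[C@@H]1[C@H](OC(C)=O)[C@@](O[Si](CC)(CC)CC)(CO[Si](CC)(CC)CC)[C@@H](C)C(=O)N(C)OC
F7 | step 29 | acyclic (3Z)-diene allylic bromide C7 aldehyde | Cl/C=C(\CBr)/C=C\[C@H](OC(C)=O)[C@@]1(C)C=C[C@@H](OC(C)=O)[C@@](C)(O[Si](CC)(CC)CC)[C@@H]1[C@H](OC(C)=O)[C@@](O[Si](CC)(CC)CC)(C=O)[C@@H](C)C(=O)N(C)OC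
F8 | step 29 | macrocyclic O7-trimethylsilyl ether Weinreb amide | C=C1/C=C\[C@H](OC(C)=O)[C@@]2(C)C=C[C@@H](OC(C)=O)[C@@](C)(O[Si](CC)(CC)CC)[C@@H]2[C@H](OC(C)=O)[C@](O[Si](CC)(CC)CC)([C@@H](C)C(=O)N(C)OC)[C@@H](O[Si](C)(C)C)[C@H]1Cl
F9 | step 29 | macrocyclic triol Weinreb amide | C=C1/C=C\[C@H](OC(C)=O)[C@@]2(C)C=C[C@@H](OC(C)=O)[C@@](C)(O)[C@@H]2[C@H](OC(C)=O)[C@](O)([C@@H](C)C(=O)N(C)OC)[C@@H](O)[C@H]1Cl
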